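## Retrosynthetic overview
1. 10 ⇒ 9: both C–Br bonds are made last from the two C–O bonds of a fused 2,5-dihydrofuran, with inversion at the secondary carbon. Until then the ring oxygen stores that configuration and holds the ethylidene geometry.
2. 9 ⇒ 8 ⇒ 6: the allylic C–Cl comes from the ketone (reduction, then SN2 inversion). The neopentyl C–Cl comes from conjugate addition of HCl to the remaining enone, trans to the ring oxygen.
3. 6 ⇒ 2 + glycolaldehyde: the key C–O disconnection. A desymmetrising oxa-Michael addition to one of two enantiotopic faces of an enone carbon is locked by aldol condensation.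
4. 2 ⇒ 1: dehydrogenation of a commercial enone.
5. Ring order: the carbocycle (ring A) is bought with 1. The dihydrofuran (ring B) is closed in step 2 and opened in step 5.

Locants for 6–9 are benzofuran locants: C4, C6 and C7a become C4, C6 and C2 of the target.

Assumption: the cinchona-derived amine is taken to be the pseudoenantiomer that delivers (7aR)-6.

## Route

Step 1
Reactants: 1 4,4-dimethylcyclohex-2-en-1-one
Product: 2 4,4-dimethylcyclohexa-2,5-dien-1-one
Conditions: DDQ (1.3 equiv), 1,4-dioxane, reflux, 24 h
Reagents that add atoms: none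
Why: DDQ dehydrogenation of an enone (hydride abstraction from the dienol) stops at the cross-conjugated dienone because the quaternary carbon blocks aromatisation, and no stereocentre is formed.

Step 2
Reactants: 2 4,4-dimethylcyclohexa-2,5-dien-1-one (1.5 equiv); 3 1,4-dioxane-2,5-diol (glycolaldehyde dimer, 0.5 equiv)
Product: 6 (7aR)-7,7-dimethyl-7,7a-dihydro-1-benzofuran-4(2H)-one, via glycolaldehyde 4 (not isolated), via oxa-Michael adduct 5 (not isolated)
Conditions: 9-amino-9-deoxy-epi-quinine or 9-amino-9-deoxy-epi-quinidine (20 mol %; pseudoenantiomer chosen for (7aR)-6), CF3CO2H (40 mol %), 1,4-dioxane, 45 °C, 3 added in four portions over 24 h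
Reagents that add atoms: 1,4-dioxane-2,5-diol (compound 3), OC1COC(O)CO1
Why: Proposed new method: the primary amine turns 2 into a cross-conjugated iminium ion, the protonated quinuclidine guides the hydroxyl group of slowly released glycolaldehyde to one of the two enantiotopic faces of a β-carbon (C–O bond, sets C7a), the resulting dienamine closes on the tethered aldehyde (5-exo enamine aldol), and irreversible E1cB loss of water pulls the reversible oxa-Michael step forward and fixes the alkene inside the five-membered ring, while the α-branched product re-enters the cycle slowly so a second annulation is suppressed; the closest known reaction types are the amine-catalysed oxa-Michael/aldol-condensation domino of salicylaldehydes with cyclohexenones, the sulfa-Michael/aldol domino of mercaptoacetaldehyde dimer, and iminium-catalysed hydroperoxide addition to cyclic enones.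

Step 3
Reactants: 6 (7aR)-7,7-dimethyl-7,7a-dihydro-1-benzofuran-4(2H)-one
Product: 8 (4R,6S,7aS)-6-chloro-7,7-dimethyl-2,4,5,6,7,7a-hexahydro-1-benzofuran-4-ol, via chloro ketone 7 (not isolated)
Conditions: HCl (2 M in Et2O, 3 equiv), CH2Cl2, −40 °C; volatiles off at −20 °C; then (S)-2-methyl-CBS-oxazaborolidine (20 mol %), catecholborane (1.8 equiv), toluene, −78 °C; pH 7 buffer
Reagents that add atoms: hydrogen chloride, Cl
Why: Conjugate hydrochlorination then CBS reduction: chloride adds to the protonated dienone at the α-unbranched endocyclic β-carbon, axially and anti to the pseudoaxial methyl group, so trans to the ring oxygen (the trans rule for 5-substituted cyclohexenones, sets C6), and the labile β-chloro ketone is reduced at once from the face opposite the axial chlorine, a substrate bias matched by the (S)-catalyst (alkenyl as large group), giving the (4R)-carbinol cis to chlorine and turning any minor enantiomer into a separable diastereomer.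

Step 4
Reactants: 8 (4R,6S,7aS)-6-chloro-7,7-dimethyl-2,4,5,6,7,7a-hexahydro-1-benzofuran-4-ol
Product: 9 (4S,6S,7aR)-4,6-dichloro-7,7-dimethyl-2,4,5,6,7,7a-hexahydro-1-benzofuran
Conditions: PPh3 (1.5 equiv), hexachloroacetone (3 equiv), CH2Cl2, −20 to 0 °C, 30 min
Reagents that add atoms: hexachloroacetone, ClC(Cl)(Cl)C(=O)C(Cl)(Cl)Cl
Why: Appel-type deoxychlorination in the variant used for allylic alcohols proceeds through an alkoxyphosphonium chloride that collapses by direct SN2 with inversion and without allylic shift, turning the axial (4R)-alcohol into the (4S)-chloride trans to the C6 chloride while the ether and the neopentyl chloride are inert.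

Step 5
Reactants: 9 (4S,6S,7aR)-4,6-dichloro-7,7-dimethyl-2,4,5,6,7,7a-hexahydro-1-benzofuran
Product: 10 (2S,3Z,4S,6S)-2-bromo-3-(2-bromoethylidene)-4,6-dichloro-1,1-dimethylcyclohexane
Conditions: Ph3PBr2 (1.3 equiv), ClCH2CH2Cl, 0 to 50 °C, dark
Reagents that add atoms: dibromotriphenylphosphorane, BrP(Br)(c1ccccc1)(c1ccccc1)c1ccccc1
Why: Ether-to-dibromide cleavage with dibromotriphenylphosphorane (its second half is an Appel bromination): bromide opens the phosphonium-activated bis-allylic ether at the primary allylic carbon, and the remaining secondary alkoxyphosphonium salt, which has no β-hydrogen to eliminate, is displaced with inversion (directly or by backside participation of the neighbouring CH2Br bromine, both giving the same result) to set the (2S)-C–Br cis to the C6 chloride, with the Z geometry carried over from the ring.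

## Compound list
1 | 4,4-dimethylcyclohex-2-en-1-one | CC1(C)CCC(=O)C=C1 | starting material
2 | 4,4-dimethylcyclohexa-2,5-dien-1-one | CC1(C)C=CC(=O)C=C1 | intermediate
3 | 1,4-dioxane-2,5-diol (glycolaldehyde dimer) | OC1COC(O)CO1 | starting material
4 | glycolaldehyde | OCC=O | intermediate
5 | 2-{[(1S)-2,2-dimethyl-5-oxocyclohex-3-en-1-yl]oxy}acetaldehyde | O=CCO[C@H]1CC(=O)C=CC1(C)C | intermediate
6 | (7aR)-7,7-dimethyl-7,7a-dihydro-1-benzofuran-4(2H)-one | O=C1C=CC(C)(C)[C@H]2OCC=C12 | intermediate
7 | (6S,7aS)-6-chloro-7,7-dimethyl-5,6,7,7a-tetrahydro-1-benzofuran-4(2H)-one | O=C1C[C@H](Cl)C(C)(C)[C@H]2OCC=C12 | intermediate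
8 | (4R,6S,7aS)-6-chloro-7,7-dimethyl-2,4,5,6,7,7a-hexahydro-1-benzofuran-4-ol | O[C@@H]1C[C@H](Cl)C(C)(C)[C@H]2OCC=C12 | intermediate
9 | (4S,6S,7aR)-4,6-dichloro-7,7-dimethyl-2,4,5,6,7,7a-hexahydro-1-benzofuran | Cl[C@H]1C[C@H](Cl)C(C)(C)[C@H]2OCC=C12 | intermediate
10 | (2S,3Z,4S,6S)-2-bromo-3-(2-bromoethylidene)-4,6-dichloro-1,1-dimethylcyclohexane | CC1(C)[C@H](Br)/C(=C\CBr)[C@@H](Cl)C[C@@H]1Cl | target

## Step count
Total step count: 5. Longest linear sequence: 5 (1 → 2 → 6 → 8 → 9 → 10).

## Steps most likely to fail

**Step 2 (the proposed new step).**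
- The catalyst amine may be tied up or degraded by glycolaldehyde (imine formation, hydroxy-imine rearrangement, self-aldol).
- The β-carbon is neopentyl, so attack may be slow.
- The level and sense of induction are untested.

The fallback sets out from 2 and returns at 6, using known reactions only.
- Iodine and pyridine in CH2Cl2 give 2-iodo-4,4-dimethylcyclohexa-2,5-dien-1-one F1.
- CBS reduction with (R)-2-methyl-CBS-oxazaborolidine and catecholborane gives (1S)-2-iodo-4,4-dimethylcyclohexa-2,5-dien-1-ol F2.
- Stille coupling with tributyl(vinyl)stannane and Pd(PPh3)4 in DMF gives (1S)-2-ethenyl-4,4-dimethylcyclohexa-2,5-dien-1-ol F3.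
- Hydroxyl-directed epoxidation of the trisubstituted alkene with VO(acac)2 and t-BuOOH gives the syn vinyl oxirane (1S,2S,6R)-1-ethenyl-5,5-dimethyl-7-oxabicyclo[4.1.0]hept-3-en-2-ol F4.
- Cu(hfacac)2-catalysed ring expansion of the vinyl oxirane in hot toluene keeps the secondary C–O bond. It gives (4S,7aR)-7,7-dimethyl-2,4,7,7a-tetrahydro-1-benzofuran-4-ol F5.
- MnO2 oxidation of this bis-allylic alcohol returns 6.

**Step 3.**
- Chloride may add at the exocyclic enone carbon instead.
- That mode can go on to open the allylic ether in an SN2' sense.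
- All HCl additions are reversible, so 7 may be only part of an equilibrium mixture.

The fallback sets out from 6 and returns at 7. It replaces the reversible heteroatom addition by an irreversible one.
- Conjugate borylation (B2pin2, CuCl, DPEphos, catalytic NaOtBu, MeOH, THF) attacks the α-unbranched endocyclic enone from the same face. It gives (6S,7aR)-7,7-dimethyl-6-(4,4,5,5-tetramethyl-1,3,2-dioxaborolan-2-yl)-5,6,7,7a-tetrahydro-1-benzofuran-4(2H)-one F6.
- NaBO3·4H2O oxidises it with retention to (6S,7aR)-6-hydroxy-7,7-dimethyl-5,6,7,7a-tetrahydro-1-benzofuran-4(2H)-one F7.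
- Stereoretentive chlorination through the chlorosulfite (SOCl2, then 10 mol % TiCl4, CH2Cl2, 0 °C, front-side delivery) gives 7. This is reduced as in step 3.

**Step 5.**
- Bromide may attack the ethylidene carbon (SN2') rather than the neopentyl allylic carbon.
- Warm bromide may exchange the allylic chloride.
- Warm bromide may also erode the alkene geometry.

The fallback sets out from 9 and returns at 10. It separates the two C–O cleavages so that each runs cold.
- B-bromodimethylborane in CH2Cl2 at −78 °C opens the ether by SN2 at the primary allylic carbon only. It gives (1R,2E,3S,5S)-2-(2-bromoethylidene)-3,5-dichloro-6,6-dimethylcyclohexan-1-ol F8. The geometry is unchanged; the descriptor changes because oxygen replaces bromine.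
- A separate Appel bromination (CBr4, PPh3, CH2Cl2, −20 °C) inverts the carbinol carbon to give 10.

## Further compounds
F1 | step 2 | 2-iodo-4,4-dimethylcyclohexa-2,5-dien-1-one | CC1(C)C=CC(=O)C(I)=C1
F2 | step 2 | (1S)-2-iodo-4,4-dimethylcyclohexa-2,5-dien-1-ol | O[C@H]1C=CC(C)(C)C=C1I
F3 | step 2 | (1S)-2-ethenyl-4,4-dimethylcyclohexa-2,5-dien-1-ol | O[C@H]1C=CC(C)(C)C=C1C=C
F4 | step 2 | (1S,2S,6R)-1-ethenyl-5,5-dimethyl-7-oxabicyclo[4.1.0]hept-3-en-2-ol | O[C@H]1C=CC(C)(C)[C@H]2O[C@@]12C=C
F5 | step 2 | (4S,7aR)-7,7-dimethyl-2,4,7,7a-tetrahydro-1-benzofuran-4-ol | O[C@H]1C=CC(C)(C)[C@H]2OCC=C12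
F6 | step 3 | (6S,7aR)-7,7-dimethyl-6-(4,4,5,5-tetramethyl-1,3,2-dioxaborolan-2-yl)-5,6,7,7a-tetrahydro-1-benzofuran-4(2H)-one | O=C1C[C@H](B3OC(C)(C)C(C)(C)O3)C(C)(C)[C@H]2OCC=C12
F7 | step 3 | (6S,7aR)-6-hydroxy-7,7-dimethyl-5,6,7,7a-tetrahydro-1-benzofuran-4(2H)-one | O=C1C[C@H](O)C(C)(C)[C@H]2OCC=C12
F8 | step 5 | (1R,2E,3S,5S)-2-(2-bromoethylidene)-3,5-dichloro-6,6-dimethylcyclohexan-1-ol | CC1(C)[C@@H](O)/C(=C\CBr)[C@@H](Cl)C[C@@H]1Cl
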